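**Retrosynthetic overview**
1. Numbering: flavan O1/C2–C8a (rings A and C), C1'–C6' (ring B), O1''/C2''–C4'' (ring D, fused at C3'–C4'). The last disconnection opens ring C at C3–C4 and O1–C2: an inverse-demand oxa-[4+2] between an A-ring o-quinone methide (o-QM) and a B/D-ring styrene, which joins the two halves and sets C2.
2. Enabling feature: C4 is a CH2 on C4a, ortho to the phenol carbon C8a (O1) and para to O7, so ring A can be unmasked as the o-QM O1=C8a–C4a=C4. C2 is benzylic to ring B, whose C4' (para to C1') carries the ring-D oxygen, so the vinyl arene is electron-rich and polarised to take O1 at C2.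
3. A half (five steps from 2,4-dihydroxybenzaldehyde): the 6-(1,1-dimethylallyl) group comes from aromatic Claisen rearrangement of the O7 prenyl ether; the aldehyde carbon becomes C4.
4. B/D half (ten steps from 6-bromoveratraldehyde): ring D by propargyl Claisen/oxa-6π closure, C3'' by Jacobsen epoxidation and benzylic hydride opening, the 2'-prenyl group by Stille coupling, the vinyl group by Wittig reaction.
5. Ring order: A and B purchased, D (step 9), C last (step 16); global desilylation ends the route.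

Key step: step 16

Remark: the sense of induction of the chiral acid in step 16 cannot be predicted with certainty; the catalyst enantiomer used is the one that delivers the required face.

**Route**

Step 1
Reactants: 1 2,4-dihydroxybenzaldehyde
Product: 2 2-hydroxy-4-[(3-methylbut-2-en-1-yl)oxy]benzaldehyde
Conditions: prenyl bromide (1.05 equiv), K2CO3 (1.1 equiv), acetone, rt
Reagents that add atoms: prenyl bromide (1-bromo-3-methylbut-2-ene), CC(C)=CCBr
Why: Williamson etherification occurs at the 4-OH, which is the more acidic and is not held in the hydrogen bond to the formyl group.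

Step 2
Reactants: 2 2-hydroxy-4-[(3-methylbut-2-en-1-yl)oxy]benzaldehyde
Product: 3 2-formyl-5-[(3-methylbut-2-en-1-yl)oxy]phenyl pivalate
Conditions: PivCl, Et3N, DMAP (cat.), CH2Cl2, 0 °C to rt
Reagents that add atoms: pivaloyl chloride, CC(C)(C)C(Cl)=O
Why: DMAP-catalysed acylation caps the chelated 2-OH as a heat-stable pivalate and removes the O–H···O=C chelate that would steer the coming Claisen rearrangement to C3.

Step 3
Reactants: 3 2-formyl-5-[(3-methylbut-2-en-1-yl)oxy]phenyl pivalate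
Product: 5 2-formyl-5-hydroxy-4-(2-methylbut-3-en-2-yl)phenyl pivalate, via ortho-dienone 4 (not isolated)
Conditions: PhNEt2, 190 °C, Ar
Reagents that add atoms: none
Why: Aromatic Claisen rearrangement ([3,3]) should deliver the inverted 1,1-dimethylallyl group to the free, unhindered ortho carbon C5 rather than to C3 between the two oxygens, and tautomerisation of dienone 4 gives the phenol.

Step 4
Reactants: 5 2-formyl-5-hydroxy-4-(2-methylbut-3-en-2-yl)phenyl pivalate
Product: 6 5-[(tert-butyldimethylsilyl)oxy]-2-formyl-4-(2-methylbut-3-en-2-yl)phenyl pivalate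
Conditions: TBSOTf, 2,6-lutidine, CH2Cl2, 0 °C
Reagents that add atoms: tert-butyldimethylsilyl triflate, CC(C)(C)[Si](C)(C)OS(=O)(=O)C(F)(F)F
Why: Silylation of the hindered phenol with the silyl triflate keeps O7 as a donor that will stabilise the o-QM and is cleaved by fluoride at the end.

Step 5
Reactants: 6 5-[(tert-butyldimethylsilyl)oxy]-2-formyl-4-(2-methylbut-3-en-2-yl)phenyl pivalate
Product: 7 5-[(tert-butyldimethylsilyl)oxy]-2-(hydroxymethyl)-4-(2-methylbut-3-en-2-yl)phenol
Conditions: DIBAL-H (5 equiv), CH2Cl2, −78 to −20 °C; Rochelle salt work-up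
Reagents that add atoms: none
Why: Hydride reduction with excess DIBAL-H should reduce the aldehyde to the benzylic alcohol and cleave the aryl pivalate in one operation, while the aryl silyl ether and the alkene are inert.

Step 6
Reactants: 8 2-bromo-4,5-dimethoxybenzaldehyde (6-bromoveratraldehyde)
Product: 9 2-bromo-4,5-dihydroxybenzaldehyde
Conditions: BBr3 (3 equiv), CH2Cl2, −78 °C to rt; H2O
Reagents that add atoms: none
Why: BBr3 demethylation cleaves both aryl methyl ethers at a stage where no acid-sensitive group is present.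

Step 7
Reactants: 9 2-bromo-4,5-dihydroxybenzaldehyde
Product: 10 2-bromo-5-hydroxy-4-[(2-methylbut-3-yn-2-yl)oxy]benzaldehyde
Conditions: 3-chloro-3-methylbut-1-yne (1.1 equiv), DBU (1.05 equiv), CuCl2·2H2O (1 mol%), MeCN, 0 °C
Reagents that add atoms: 3-chloro-3-methylbut-1-yne, CC(C)(Cl)C#C
Why: Copper-catalysed propargylic etherification of a phenoxide; one equivalent of base should ionise only the more acidic 4-OH (para to the formyl group), as in the known 4-O-selective monoalkylation of 3,4-dihydroxybenzaldehydes.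

Step 8
Reactants: 10 2-bromo-5-hydroxy-4-[(2-methylbut-3-yn-2-yl)oxy]benzaldehyde
Product: 11 2-bromo-4-[(2-methylbut-3-yn-2-yl)oxy]-5-[(triisopropylsilyl)oxy]benzaldehyde
Conditions: TIPSOTf, 2,6-lutidine, CH2Cl2, 0 °C
Reagents that add atoms: triisopropylsilyl triflate, CC(C)[Si](C(C)C)(C(C)C)OS(=O)(=O)C(F)(F)F
Why: Silyl ether formation; TIPS is chosen to withstand the thermal, oxidative, hydride and organometallic steps and to leave with fluoride.

Step 9
Reactants: 11 2-bromo-4-[(2-methylbut-3-yn-2-yl)oxy]-5-[(triisopropylsilyl)oxy]benzaldehyde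
Product: 13 5-bromo-2,2-dimethyl-8-[(triisopropylsilyl)oxy]-2H-chromene-6-carbaldehyde, via o-allenylphenol 12 (not isolated)
Conditions: PhNEt2, 190 °C, Ar
Reagents that add atoms: none
Why: Aryl propargyl ether Claisen rearrangement goes to the only free ortho carbon (the other carries OTIPS), and tautomerisation to 12, 1,5-H shift and oxa-6π electrocyclisation then close ring D as the 2,2-dimethyl-2H-chromene.

Step 10
Reactants: 13 5-bromo-2,2-dimethyl-8-[(triisopropylsilyl)oxy]-2H-chromene-6-carbaldehyde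
Product: 14 (3S,4S)-5-bromo-3,4-epoxy-2,2-dimethyl-8-[(triisopropylsilyl)oxy]chromane-6-carbaldehyde
Conditions: (S,S)-Jacobsen Mn(salen)Cl (5 mol%), mCPBA, NMO, CH2Cl2, −78 °C
Reagents that add atoms: mCPBA (3-chloroperoxybenzoic acid), O=C(OO)c1cccc(Cl)c1
Why: Jacobsen epoxidation, for which 2,2-dimethylchromenes are the best substrate class; the (S,S)-catalyst is expected, by analogy with 2,2-dimethylchromene itself, to give the (3S,4S)-epoxide, and the low-temperature mCPBA/NMO protocol spares the aldehyde and the silyl ether.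

Step 11
Reactants: 14 (3S,4S)-5-bromo-3,4-epoxy-2,2-dimethyl-8-[(triisopropylsilyl)oxy]chromane-6-carbaldehyde
Product: 15 (3S)-5-bromo-6-(hydroxymethyl)-2,2-dimethyl-8-[(triisopropylsilyl)oxy]chroman-3-ol
Conditions: LiAlH4, THF, 0 °C
Reagents that add atoms: none
Why: LiAlH4 reduces the aldehyde and should open the epoxide by SN2 attack at the benzylic C4 (C3 is neopentylic), so the C3–O bond is untouched and C3 keeps its (S) configuration.

Step 12
Reactants: 15 (3S)-5-bromo-6-(hydroxymethyl)-2,2-dimethyl-8-[(triisopropylsilyl)oxy]chroman-3-ol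
Product: 16 (3S)-5-bromo-3-hydroxy-2,2-dimethyl-8-[(triisopropylsilyl)oxy]chromane-6-carbaldehyde
Conditions: activated MnO2, CH2Cl2, rt
Reagents that add atoms: none
Why: MnO2 oxidises only the benzylic primary alcohol back to the aldehyde; the secondary alcohol is not benzylic and stays.

Step 13
Reactants: 16 (3S)-5-bromo-3-hydroxy-2,2-dimethyl-8-[(triisopropylsilyl)oxy]chromane-6-carbaldehyde
Product: 17 (3S)-5-bromo-2,2-dimethyl-3-[(triethylsilyl)oxy]-8-[(triisopropylsilyl)oxy]chromane-6-carbaldehyde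
Conditions: TESOTf, 2,6-lutidine, CH2Cl2, −78 to 0 °C
Reagents that add atoms: triethylsilyl triflate, CC[Si](CC)(CC)OS(=O)(=O)C(F)(F)F
Why: Silylation of the neopentylic secondary alcohol with the reactive triflate ensures that no free alcohol can trap the o-QM in step 16.

Step 14
Reactants: 17 (3S)-5-bromo-2,2-dimethyl-3-[(triethylsilyl)oxy]-8-[(triisopropylsilyl)oxy]chromane-6-carbaldehyde
Product: 18 (3S)-2,2-dimethyl-5-(3-methylbut-2-en-1-yl)-3-[(triethylsilyl)oxy]-8-[(triisopropylsilyl)oxy]chromane-6-carbaldehyde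
Conditions: tributyl(prenyl)stannane (1.3 equiv), Pd(PPh3)4 (5 mol%), DMF, 90 °C
Reagents that add atoms: tributyl(3-methylbut-2-en-1-yl)stannane, CCCC[Sn](CCCC)(CCCC)CC=C(C)C
Why: Stille coupling; the bromide is activated by the ortho formyl group, and allyl transfer from the prenylstannane should occur at the unsubstituted terminus to give the linear prenyl group.

Step 15
Reactants: 18 (3S)-2,2-dimethyl-5-(3-methylbut-2-en-1-yl)-3-[(triethylsilyl)oxy]-8-[(triisopropylsilyl)oxy]chromane-6-carbaldehyde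
Product: 19 (3S)-6-ethenyl-2,2-dimethyl-5-(3-methylbut-2-en-1-yl)-3-[(triethylsilyl)oxy]-8-[(triisopropylsilyl)oxy]chromane
Conditions: Ph3PCH3Br, KOtBu, THF, 0 °C
Reagents that add atoms: methyltriphenylphosphonium bromide, C[P+](c1ccccc1)(c1ccccc1)c1ccccc1.[Br-]
Why: Wittig methylenation of the aryl aldehyde; the silyl ethers and the prenyl group are inert to the non-stabilised ylide at 0 °C.

Step 16
Reactants: 7 5-[(tert-butyldimethylsilyl)oxy]-2-(hydroxymethyl)-4-(2-methylbut-3-en-2-yl)phenol; 19 (3S)-6-ethenyl-2,2-dimethyl-5-(3-methylbut-2-en-1-yl)-3-[(triethylsilyl)oxy]-8-[(triisopropylsilyl)oxy]chromane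
Product: 21 (2S)-7-[(tert-butyldimethylsilyl)oxy]-6-(2-methylbut-3-en-2-yl)-2-[(3S)-2,2-dimethyl-5-(3-methylbut-2-en-1-yl)-3-[(triethylsilyl)oxy]-8-[(triisopropylsilyl)oxy]chroman-6-yl]chromane, via o-quinone methide 20 (not isolated)
Conditions: 3,3'-bis(2,4,6-triisopropylphenyl)-H8-BINOL N-triflylphosphoramide (10 mol%, the enantiomer that gives the (2S)-flavan 21), 5 Å MS, toluene, −30 °C; 7 (1.5 equiv) added slowly to 19
Reagents that add atoms: none
Why: Proposed new method: the chiral Brønsted acid ionises the benzylic alcohol of 7 (its carbon is ortho to the O1 phenol and para to the O7 silyl ether, so water is lost easily) to the o-QM 20, held in the chiral pocket by hydrogen bonding to its carbonyl oxygen, and this 1-oxadiene adds across the vinyl group of 19 in an asynchronous inverse-demand oxa-[4+2] cycloaddition in which C4–C3 bonding leads and O1 then bonds to the benzylic C2 that the para ring-D oxygen stabilises. The closest known reaction type is the chiral N-triflylphosphoramide-catalysed [4+2] cycloaddition of styrenes with o-QMs generated from o-hydroxybenzhydryl alcohols; the extension is to a methide carbon that carries no aryl group. Ring C is closed by [4+2] cycloaddition (formally a 6-endo collapse of the phenolic oxygen onto the benzylic cation if the process is stepwise). The C2 stereocentre is set by the catalyst, which must select the face of the planar o-QM and the endo or exo orientation of the styrene together, the two elements the precedent controls as ee and dr; the C3'' centre is remote and should not interfere. The step needs O1 to bond to the benzylic carbon (secured by the polarisation of the para-oxygenated styrene), reaction at the conjugated vinyl group rather than at the prenyl or 1,1-dimethylallyl alkenes (secured by conjugation with the donor arene), O1–C2 closure faster than capture of the benzylic cation by the ortho prenyl group (secured by the tight ion pair), and suppression of o-QM oligomerisation (secured by slow addition of 7).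

Step 17
Reactants: 21 (2S)-7-[(tert-butyldimethylsilyl)oxy]-6-(2-methylbut-3-en-2-yl)-2-[(3S)-2,2-dimethyl-5-(3-methylbut-2-en-1-yl)-3-[(triethylsilyl)oxy]-8-[(triisopropylsilyl)oxy]chroman-6-yl]chromane
Product: 22 (3S)-6-[(2S)-7-hydroxy-6-(2-methylbut-3-en-2-yl)chroman-2-yl]-2,2-dimethyl-5-(3-methylbut-2-en-1-yl)chromane-3,8-diol (CNP0323011.1)
Conditions: TBAF (4 equiv), AcOH (4 equiv), THF, 0 °C to rt, Ar
Reagents that add atoms: none
Why: Fluoride-mediated global desilylation removes the two aryl silyl ethers and the triethylsilyl ether, with acetic acid protonating the phenoxides at once; no stereocentre is touched.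

**Compound list**
1 | 2,4-dihydroxybenzaldehyde | O=Cc1ccc(O)cc1O | starting material
2 | 2-hydroxy-4-[(3-methylbut-2-en-1-yl)oxy]benzaldehyde | CC(C)=CCOc1ccc(C=O)c(O)c1 | intermediate
3 | 2-formyl-5-[(3-methylbut-2-en-1-yl)oxy]phenyl pivalate | CC(C)=CCOc1ccc(C=O)c(OC(=O)C(C)(C)C)c1 | intermediate
4 | 4-formyl-6-(2-methylbut-3-en-2-yl)-3-(pivaloyloxy)cyclohexa-2,4-dien-1-one (ortho-dienone) | O=C1C=C(OC(=O)C(C)(C)C)C(C=O)=CC1C(C)(C)C=C | intermediate
5 | 2-formyl-5-hydroxy-4-(2-methylbut-3-en-2-yl)phenyl pivalate | C=CC(C)(C)c1cc(C=O)c(OC(=O)C(C)(C)C)cc1O | intermediate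
6 | 5-[(tert-butyldimethylsilyl)oxy]-2-formyl-4-(2-methylbut-3-en-2-yl)phenyl pivalate | C=CC(C)(C)c1cc(C=O)c(OC(=O)C(C)(C)C)cc1O[Si](C)(C)C(C)(C)C | intermediate
7 | 5-[(tert-butyldimethylsilyl)oxy]-2-(hydroxymethyl)-4-(2-methylbut-3-en-2-yl)phenol | C=CC(C)(C)c1cc(CO)c(O)cc1O[Si](C)(C)C(C)(C)C | intermediate
8 | 2-bromo-4,5-dimethoxybenzaldehyde | COc1cc(Br)c(C=O)cc1OC | starting material
9 | 2-bromo-4,5-dihydroxybenzaldehyde | Oc1cc(Br)c(C=O)cc1O | intermediate
10 | 2-bromo-5-hydroxy-4-[(2-methylbut-3-yn-2-yl)oxy]benzaldehyde | C#CC(C)(C)Oc1cc(Br)c(C=O)cc1O | intermediate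
11 | 2-bromo-4-[(2-methylbut-3-yn-2-yl)oxy]-5-[(triisopropylsilyl)oxy]benzaldehyde | C#CC(C)(C)Oc1cc(Br)c(C=O)cc1O[Si](C(C)C)(C(C)C)C(C)C | intermediate
12 | 2-bromo-4-hydroxy-3-(3-methylbuta-1,2-dien-1-yl)-5-[(triisopropylsilyl)oxy]benzaldehyde (o-allenylphenol) | CC(C)=C=Cc1c(Br)c(C=O)cc(O[Si](C(C)C)(C(C)C)C(C)C)c1O | intermediate
13 | 5-bromo-2,2-dimethyl-8-[(triisopropylsilyl)oxy]-2H-chromene-6-carbaldehyde | O=Cc1cc(O[Si](C(C)C)(C(C)C)C(C)C)c2c(c1Br)C=CC(C)(C)O2 | intermediate
14 | (3S,4S)-5-bromo-3,4-epoxy-2,2-dimethyl-8-[(triisopropylsilyl)oxy]chromane-6-carbaldehyde | O=Cc1cc(O[Si](C(C)C)(C(C)C)C(C)C)c2c(c1Br)[C@@H]1O[C@@H]1C(C)(C)O2 | intermediate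
15 | (3S)-5-bromo-6-(hydroxymethyl)-2,2-dimethyl-8-[(triisopropylsilyl)oxy]chroman-3-ol | OCc1cc(O[Si](C(C)C)(C(C)C)C(C)C)c2c(c1Br)C[C@H](O)C(C)(C)O2 | intermediate
16 | (3S)-5-bromo-3-hydroxy-2,2-dimethyl-8-[(triisopropylsilyl)oxy]chromane-6-carbaldehyde | O=Cc1cc(O[Si](C(C)C)(C(C)C)C(C)C)c2c(c1Br)C[C@H](O)C(C)(C)O2 | intermediate
17 | (3S)-5-bromo-2,2-dimethyl-3-[(triethylsilyl)oxy]-8-[(triisopropylsilyl)oxy]chromane-6-carbaldehyde | O=Cc1cc(O[Si](C(C)C)(C(C)C)C(C)C)c2c(c1Br)C[C@H](O[Si](CC)(CC)CC)C(C)(C)O2 | intermediate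
18 | (3S)-2,2-dimethyl-5-(3-methylbut-2-en-1-yl)-3-[(triethylsilyl)oxy]-8-[(triisopropylsilyl)oxy]chromane-6-carbaldehyde | O=Cc1cc(O[Si](C(C)C)(C(C)C)C(C)C)c2c(c1CC=C(C)C)C[C@H](O[Si](CC)(CC)CC)C(C)(C)O2 | intermediate
19 | (3S)-6-ethenyl-2,2-dimethyl-5-(3-methylbut-2-en-1-yl)-3-[(triethylsilyl)oxy]-8-[(triisopropylsilyl)oxy]chromane | C=Cc1cc(O[Si](C(C)C)(C(C)C)C(C)C)c2c(c1CC=C(C)C)C[C@H](O[Si](CC)(CC)CC)C(C)(C)O2 | intermediate
20 | 3-[(tert-butyldimethylsilyl)oxy]-6-methylidene-4-(2-methylbut-3-en-2-yl)cyclohexa-2,4-dien-1-one (o-quinone methide) | C=CC(C)(C)C1=CC(=C)C(=O)C=C1O[Si](C)(C)C(C)(C)C | intermediate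
21 | (2S)-7-[(tert-butyldimethylsilyl)oxy]-6-(2-methylbut-3-en-2-yl)-2-[(3S)-2,2-dimethyl-5-(3-methylbut-2-en-1-yl)-3-[(triethylsilyl)oxy]-8-[(triisopropylsilyl)oxy]chroman-6-yl]chromane | C=CC(C)(C)c1cc2c(cc1O[Si](C)(C)C(C)(C)C)O[C@H](c1cc(O[Si](C(C)C)(C(C)C)C(C)C)c3c(c1CC=C(C)C)C[C@H](O[Si](CC)(CC)CC)C(C)(C)O3)CC2 | intermediate
22 | (3S)-6-[(2S)-7-hydroxy-6-(2-methylbut-3-en-2-yl)chroman-2-yl]-2,2-dimethyl-5-(3-methylbut-2-en-1-yl)chromane-3,8-diol | C=CC(C)(C)c1cc2c(cc1O)O[C@H](c1cc(O)c3c(c1CC=C(C)C)C[C@H](O)C(C)(C)O3)CC2 | target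

**Step count**
Total: 17 steps. Longest linear sequence: 12 steps (8 to 22: steps 6–15, 16, 17); the A-ring branch (steps 1–5) joins at step 16.

**Steps most likely to fail**

1. Step 16 (Proposed new method). What may go wrong: weak facial discrimination at the styrene because the methide carbon carries no substituent, self-condensation of the o-QM, or acid-induced re-ionisation of the new benzylic ether with erosion at C2. Fallback with known chemistry, setting out from 18 and 7 and returning at 21: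
   - Aldehyde 18 is treated with MeMgBr (THF, −78 °C) to give the secondary alcohol (3S)-6-(1-hydroxyethyl)-2,2-dimethyl-5-(3-methylbut-2-en-1-yl)-3-[(triethylsilyl)oxy]-8-[(triisopropylsilyl)oxy]chromane F1.
   - Dess–Martin periodinane oxidises it to the methyl ketone 1-[(3S)-2,2-dimethyl-5-(3-methylbut-2-en-1-yl)-3-[(triethylsilyl)oxy]-8-[(triisopropylsilyl)oxy]chroman-6-yl]ethan-1-one F2.
   - TMSOTf/Et3N converts it into the trimethylsilyl enol ether (3S)-2,2-dimethyl-5-(3-methylbut-2-en-1-yl)-3-[(triethylsilyl)oxy]-8-[(triisopropylsilyl)oxy]-6-[1-(trimethylsilyloxy)ethenyl]chromane F3.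
   - Mukaiyama–Michael addition of F3 to the o-QM released from 7 under achiral acid catalysis (diphenyl phosphate, CH2Cl2, −40 °C) gives, after work-up, the ketone 3-[4-[(tert-butyldimethylsilyl)oxy]-2-hydroxy-5-(2-methylbut-3-en-2-yl)phenyl]-1-[(3S)-2,2-dimethyl-5-(3-methylbut-2-en-1-yl)-3-[(triethylsilyl)oxy]-8-[(triisopropylsilyl)oxy]chroman-6-yl]propan-1-one F4.
   - Noyori transfer hydrogenation (RuCl[(R,R)-TsDPEN](p-cymene), HCO2H/Et3N), which leaves the alkenes alone, should give the (1R)-carbinol (1R)-3-[4-[(tert-butyldimethylsilyl)oxy]-2-hydroxy-5-(2-methylbut-3-en-2-yl)phenyl]-1-[(3S)-2,2-dimethyl-5-(3-methylbut-2-en-1-yl)-3-[(triethylsilyl)oxy]-8-[(triisopropylsilyl)oxy]chroman-6-yl]propan-1-ol F5.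
   - Mitsunobu cyclisation (PPh3, DIAD, THF, 0 °C) closes ring C with inversion to the (2S)-flavan 21.

2. Step 3. What may go wrong: migration to the wrong ortho carbon (C3), or abnormal Claisen rearrangement and cyclisation of the new phenol onto the 1,1-dimethylallyl group at the reaction temperature. Fallback, setting out from 1 and returning at 7:
   - 1 is brominated (NBS, MeCN, 0 °C) to 5-bromo-2,4-dihydroxybenzaldehyde F6, which fixes the position by the halogen.
   - Ligand-controlled, γ-selective Suzuki–Miyaura coupling with prenylboronic acid pinacol ester installs the tertiary allyl group and gives 2,4-dihydroxy-5-(2-methylbut-3-en-2-yl)benzaldehyde F7.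
   - Silylation of the non-chelated 4-OH (TBSCl, imidazole) gives 4-[(tert-butyldimethylsilyl)oxy]-2-hydroxy-5-(2-methylbut-3-en-2-yl)benzaldehyde F8.
   - NaBH4 reduction gives 7.

3. Step 7. What may go wrong: loss of site selectivity between the two catechol hydroxyls, double alkylation, or sequestration of the copper by the catechol. Fallback, setting out from 9 and returning at 11:
   - 9 is converted into its dianion (NaH, 2.2 equiv, THF/DMF, 0 °C) and silylated with one equivalent of TIPSCl at the more nucleophilic 5-oxygen, giving 2-bromo-4-hydroxy-5-[(triisopropylsilyl)oxy]benzaldehyde F9. Any silyl migration should converge on the same isomer, since it leaves the better stabilised 4-phenoxide free.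
   - The single remaining phenol is then etherified with 3-chloro-3-methylbut-1-yne (DBU, CuCl2 cat., MeCN) to give 11.

**Further compounds**
F1 | step 16 | (3S)-6-(1-hydroxyethyl)-2,2-dimethyl-5-(3-methylbut-2-en-1-yl)-3-[(triethylsilyl)oxy]-8-[(triisopropylsilyl)oxy]chromane | CC(O)c1cc(O[Si](C(C)C)(C(C)C)C(C)C)c2c(c1CC=C(C)C)C[C@H](O[Si](CC)(CC)CC)C(C)(C)O2
F2 | step 16 | 1-[(3S)-2,2-dimethyl-5-(3-methylbut-2-en-1-yl)-3-[(triethylsilyl)oxy]-8-[(triisopropylsilyl)oxy]chroman-6-yl]ethan-1-one | CC(=O)c1cc(O[Si](C(C)C)(C(C)C)C(C)C)c2c(c1CC=C(C)C)C[C@H](O[Si](CC)(CC)CC)C(C)(C)O2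
F3 | step 16 | (3S)-2,2-dimethyl-5-(3-methylbut-2-en-1-yl)-3-[(triethylsilyl)oxy]-8-[(triisopropylsilyl)oxy]-6-[1-(trimethylsilyloxy)ethenyl]chromane | C=C(O[Si](C)(C)C)c1cc(O[Si](C(C)C)(C(C)C)C(C)C)c2c(c1CC=C(C)C)C[C@H](O[Si](CC)(CC)CC)C(C)(C)O2
F4 | step 16 | 3-[4-[(tert-butyldimethylsilyl)oxy]-2-hydroxy-5-(2-methylbut-3-en-2-yl)phenyl]-1-[(3S)-2,2-dimethyl-5-(3-methylbut-2-en-1-yl)-3-[(triethylsilyl)oxy]-8-[(triisopropylsilyl)oxy]chroman-6-yl]propan-1-one | C=CC(C)(C)c1cc(CCC(=O)c2cc(O[Si](C(C)C)(C(C)C)C(C)C)c3c(c2CC=C(C)C)C[C@H](O[Si](CC)(CC)CC)C(C)(C)O3)c(O)cc1O[Si](C)(C)C(C)(C)C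
F5 | step 16 | (1R)-3-[4-[(tert-butyldimethylsilyl)oxy]-2-hydroxy-5-(2-methylbut-3-en-2-yl)phenyl]-1-[(3S)-2,2-dimethyl-5-(3-methylbut-2-en-1-yl)-3-[(triethylsilyl)oxy]-8-[(triisopropylsilyl)oxy]chroman-6-yl]propan-1-ol | C=CC(C)(C)c1cc(CC[C@@H](O)c2cc(O[Si](C(C)C)(C(C)C)C(C)C)c3c(c2CC=C(C)C)C[C@H](O[Si](CC)(CC)CC)C(C)(C)O3)c(O)cc1O[Si](C)(C)C(C)(C)C
F6 | step 3 | 5-bromo-2,4-dihydroxybenzaldehyde | O=Cc1cc(Br)c(O)cc1O
F7 | step 3 | 2,4-dihydroxy-5-(2-methylbut-3-en-2-yl)benzaldehyde | C=CC(C)(C)c1cc(C=O)c(O)cc1O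
F8 | step 3 | 4-[(tert-butyldimethylsilyl)oxy]-2-hydroxy-5-(2-methylbut-3-en-2-yl)benzaldehyde | C=CC(C)(C)c1cc(C=O)c(O)cc1O[Si](C)(C)C(C)(C)C
F9 | step 7 | 2-bromo-4-hydroxy-5-[(triisopropylsilyl)oxy]benzaldehyde | O=Cc1cc(O[Si](C(C)C)(C(C)C)C(C)C)c(O)cc1Br
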